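The pyran ring is disconnected at the aryl ether bond O1–C8a and, in the same operation, at C4–C4a, so the chromene arises by a [3+3] annulation of an arene with an O–C–C=C unit. The key step is a domino Suzuki–Miyaura coupling/intramolecular palladium etherification between 4-acetyl-2-iodo-6-methoxyphenyl triflate and a five-membered cyclic alkenylboronic hemiester (a 1,2-oxaborole). Its temporary B–O tether, made by ring-closing metathesis, locks the future C3=C4 bond cis and carries the C2 stereocentre from (S)-2-methylglycidol. The step exploits the cis C3=C4 alkene of the pyran ring and the C6 acetyl group para to C8a, which activates the C8a–OTf bond. Desilylation, feruloylation and phenol release finish the synthesis.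

Key step: step 6

Remark: chromene numbering (O1, C2, C3, C4, C4a, C5 to C8, C8a) is used throughout. The target is (R) at C2. (S)-2-Methylglycidol and (E)-4-acetoxy-3-methoxycinnamic acid are assumed to be purchasable. From step 6 on the chromenes should be kept from UV light, because photochemical pyran ring opening would racemise C2.

Step 1
Reactants: 1 acetovanillone (1-(4-hydroxy-3-methoxyphenyl)ethan-1-one)
Product: 2 1-(4-hydroxy-3-iodo-5-methoxyphenyl)ethan-1-one
Conditions: NIS (1.05 equiv), TsOH·H2O (10 mol %), MeCN, rt
Reagents that add atoms: N-iodosuccinimide, O=C1CCC(=O)N1I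
Why: Electrophilic aromatic iodination is directed by the free phenol to its only open ortho position (the other ortho carbon carries OMe, the para carbon the acetyl group), so iodine should enter at the carbon that becomes C4a.

Step 2
Reactants: 2 1-(4-hydroxy-3-iodo-5-methoxyphenyl)ethan-1-one
Product: 3 4-acetyl-2-iodo-6-methoxyphenyl trifluoromethanesulfonate
Conditions: Tf2O (1.2 equiv), pyridine, CH2Cl2, 0 °C
Reagents that add atoms: trifluoromethanesulfonic anhydride, O=S(=O)(OS(=O)(=O)C(F)(F)F)C(F)(F)F
Why: O-Sulfonylation of the acidic phenol with the highly electrophilic anhydride should outrun any reaction at the ketone and turns the native phenol oxygen at C8a into a leaving group.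

Step 3
Reactants: 4 (S)-2-methylglycidol ([(2S)-2-methyloxiran-2-yl]methanol)
Product: 5 tert-butyldimethyl{[(2R)-2-methyloxiran-2-yl]methoxy}silane
Conditions: TBSCl (1.1 equiv), imidazole (1.5 equiv), CH2Cl2, 0 °C to rt
Reagents that add atoms: tert-butyldimethylsilyl chloride, CC(C)(C)[Si](C)(C)Cl
Why: Silylation of the primary alcohol leaves the epoxide and the quaternary stereocentre untouched (the descriptor changes from S to R only through the CIP priorities).

Step 4
Reactants: 5 tert-butyldimethyl{[(2R)-2-methyloxiran-2-yl]methoxy}silane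
Product: 6 (2R)-1-[(tert-butyldimethylsilyl)oxy]-2-methylbut-3-en-2-ol
Conditions: Me3S+ I− (3 equiv), n-BuLi (2.9 equiv), THF, −10 °C to rt
Reagents that add atoms: trimethylsulfonium iodide, C[S+](C)C.[I-]
Why: In the sulfonium-ylide homologation of epoxides to allylic alcohols, dimethylsulfonium methylide opens the epoxide at its unsubstituted CH2 and the sulfonium betaine loses Me2S by ylide-mediated elimination; the C–O bond at the stereocentre is never broken, so the configuration is retained.

Step 5
Reactants: 6 (2R)-1-[(tert-butyldimethylsilyl)oxy]-2-methylbut-3-en-2-ol; 7 dibutyl ethenylboronate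
Product: 10 (5R)-5-{[(tert-butyldimethylsilyl)oxy]methyl}-5-methyl-2,5-dihydro-1,2-oxaborol-2-ol, via mixed vinylboronate 8 (not isolated), via cyclic butyl boronate 9 (not isolated)
Conditions: 7 (1.5 equiv), 4 Å MS, toluene, 80 °C; then second-generation Grubbs catalyst RuCl2(=CHPh)(PCy3)(H2IMes) (5 mol %), toluene, 80 °C; aqueous work-up
Reagents that add atoms: water, O
Why: In this boron-tethered ring-closing metathesis, reversible transesterification hangs the vinylboron unit on the tertiary oxygen and loss of ethylene closes a five-membered ring in which the new C=C bond can only be cis; the stereocentre is not involved.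

Step 6
Reactants: 3 4-acetyl-2-iodo-6-methoxyphenyl trifluoromethanesulfonate; 10 (5R)-5-{[(tert-butyldimethylsilyl)oxy]methyl}-5-methyl-2,5-dihydro-1,2-oxaborol-2-ol
Product: 12 1-[(2R)-2-{[(tert-butyldimethylsilyl)oxy]methyl}-8-methoxy-2-methyl-2H-chromen-6-yl]ethan-1-one, via Z-alkenyl aryl triflate 11 (not isolated)
Conditions: Pd(dppf)Cl2·CH2Cl2 (5 mol %), Cs2CO3 (3 equiv), H2O (3 equiv), 1,4-dioxane, 60 °C then 100 °C
Reagents that add atoms: none
Why: Zerovalent palladium first inserts into the C–I bond of 3, the boronate of 10 transfers its alkenyl carbon and reductive elimination gives 11 with the cis geometry imposed by the oxaborole ring, the B–O tether being hydrolysed to free the tertiary hydroxyl; a second oxidative addition into the C8a–OTf bond, carbonate-assisted binding of the tertiary alkoxide and C–O reductive elimination then forge O1–C8a. The closest known reactions are the Suzuki–Miyaura coupling of cyclic alkenylboronic hemiesters and the intramolecular Buchwald–Hartwig etherification of tertiary alcohols with bisphosphine–palladium catalysts, run here as a domino sequence. The 2H-pyran ring is closed at O1–C8a from a seven-membered aryl(alkoxo)palladium chelate, formally a 6-exo-trig attack of O1 on C8a, and direct SNAr at the acetyl-activated C8a would lead to the same product. No stereocentre is formed, and C2 keeps the configuration of 4 because its C–O bond is never broken. The step needs iodide-before-triflate selectivity (secured by the intrinsic C–I over C–OTf order of oxidative addition), retention of the Z alkene (secured by the ring of 10 and stereoretentive transmetalation) and clean O-arylation (secured by a tertiary alkoxide without carbinol hydrogen, the silyl-masked primary oxygen and the electron-poor aryl group with acetyl para to C8a, which favours C–O reductive elimination).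

Step 7
Reactants: 12 1-[(2R)-2-{[(tert-butyldimethylsilyl)oxy]methyl}-8-methoxy-2-methyl-2H-chromen-6-yl]ethan-1-one
Product: 13 1-[(2R)-2-(hydroxymethyl)-8-methoxy-2-methyl-2H-chromen-6-yl]ethan-1-one
Conditions: HF·pyridine, THF, 0 °C to rt
Reagents that add atoms: none
Why: Fluoride-driven desilylation of the primary silyl ether should leave the ketone, the chromene alkene and the stereocentre untouched.

Step 8
Reactants: 13 1-[(2R)-2-(hydroxymethyl)-8-methoxy-2-methyl-2H-chromen-6-yl]ethan-1-one; 14 (E)-4-acetoxy-3-methoxycinnamic acid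
Product: 15 [(2R)-6-acetyl-8-methoxy-2-methyl-2H-chromen-2-yl]methyl (2E)-3-(4-acetoxy-3-methoxyphenyl)prop-2-enoate
Conditions: EDC·HCl (1.5 equiv), DMAP (0.2 equiv), CH2Cl2, rt
Reagents that add atoms: none
Why: In this Steglich esterification the acylpyridinium intermediate should acylate the only free hydroxyl despite its neopentyl-type hindrance, and the E alkene of the acid is not touched.

Step 9
Reactants: 15 [(2R)-6-acetyl-8-methoxy-2-methyl-2H-chromen-2-yl]methyl (2E)-3-(4-acetoxy-3-methoxyphenyl)prop-2-enoate
Product: 16 [(2R)-6-acetyl-8-methoxy-2-methyl-2H-chromen-2-yl]methyl (2E)-3-(4-hydroxy-3-methoxyphenyl)prop-2-enoate (target)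
Conditions: pyrrolidine (2 equiv), CH2Cl2, 0 °C
Reagents that add atoms: none
Why: Chemoselective aminolysis should cleave the aryl acetate, whose phenoxide is a far better leaving group than the alkoxide of the hindered alkyl cinnamate, so the ferulate ester, ketone and chromene remain.

Compound list
1 | acetovanillone, 1-(4-hydroxy-3-methoxyphenyl)ethan-1-one | CC(=O)c1ccc(O)c(OC)c1 | starting material
2 | 1-(4-hydroxy-3-iodo-5-methoxyphenyl)ethan-1-one | CC(=O)c1cc(I)c(O)c(OC)c1 | intermediate
3 | 4-acetyl-2-iodo-6-methoxyphenyl trifluoromethanesulfonate | CC(=O)c1cc(I)c(OS(=O)(=O)C(F)(F)F)c(OC)c1 | intermediate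
4 | (S)-2-methylglycidol, [(2S)-2-methyloxiran-2-yl]methanol | OC[C@@]1(C)CO1 | starting material
5 | tert-butyldimethyl{[(2R)-2-methyloxiran-2-yl]methoxy}silane | CC(C)(C)[Si](C)(C)OC[C@@]1(C)CO1 | intermediate
6 | (2R)-1-[(tert-butyldimethylsilyl)oxy]-2-methylbut-3-en-2-ol | CC(C)(C)[Si](C)(C)OC[C@@](O)(C)C=C | intermediate
7 | dibutyl ethenylboronate | C=CB(OCCCC)OCCCC | starting material
8 | butyl (2R)-1-[(tert-butyldimethylsilyl)oxy]-2-methylbut-3-en-2-yl ethenylboronate (mixed vinylboronate) | CC(C)(C)[Si](C)(C)OC[C@@](OB(C=C)OCCCC)(C)C=C | intermediate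
9 | (5R)-2-butoxy-5-{[(tert-butyldimethylsilyl)oxy]methyl}-5-methyl-2,5-dihydro-1,2-oxaborole (cyclic butyl boronate) | CC(C)(C)[Si](C)(C)OC[C@@]1(C)C=CB(OCCCC)O1 | intermediate
10 | (5R)-5-{[(tert-butyldimethylsilyl)oxy]methyl}-5-methyl-2,5-dihydro-1,2-oxaborol-2-ol | CC(C)(C)[Si](C)(C)OC[C@@]1(C)C=CB(O)O1 | intermediate
11 | 4-acetyl-2-[(1Z,3R)-4-[(tert-butyldimethylsilyl)oxy]-3-hydroxy-3-methylbut-1-en-1-yl]-6-methoxyphenyl trifluoromethanesulfonate (Z-alkenyl aryl triflate) | CC(C)(C)[Si](C)(C)OC[C@@](O)(C)/C=C\c1cc(C(C)=O)cc(OC)c1OS(=O)(=O)C(F)(F)F | intermediate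
12 | 1-[(2R)-2-{[(tert-butyldimethylsilyl)oxy]methyl}-8-methoxy-2-methyl-2H-chromen-6-yl]ethan-1-one | CC(C)(C)[Si](C)(C)OC[C@@]1(C)C=Cc2cc(C(C)=O)cc(OC)c2O1 | intermediate
13 | 1-[(2R)-2-(hydroxymethyl)-8-methoxy-2-methyl-2H-chromen-6-yl]ethan-1-one | OC[C@@]1(C)C=Cc2cc(C(C)=O)cc(OC)c2O1 | intermediate
14 | (E)-4-acetoxy-3-methoxycinnamic acid | CC(=O)Oc1ccc(/C=C/C(=O)O)cc1OC | starting material
15 | [(2R)-6-acetyl-8-methoxy-2-methyl-2H-chromen-2-yl]methyl (2E)-3-(4-acetoxy-3-methoxyphenyl)prop-2-enoate | CC(=O)Oc1ccc(/C=C/C(=O)OC[C@@]2(C)C=Cc3cc(C(C)=O)cc(OC)c3O2)cc1OC | intermediate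
16 | [(2R)-6-acetyl-8-methoxy-2-methyl-2H-chromen-2-yl]methyl (2E)-3-(4-hydroxy-3-methoxyphenyl)prop-2-enoate | COc1cc(/C=C/C(=O)OC[C@@]2(C)C=Cc3cc(C(C)=O)cc(OC)c3O2)ccc1O | target

Total step count: 9. Longest linear sequence: 7 steps (steps 3 to 9, from 4).

Steps most likely to fail

Step 6. The domino sequence may stall after the cross-coupling, lose the triflate by S–O cleavage or hydrolysis before the ring closes, lose the iodide-before-triflate order of oxidative addition, or isomerise the Z alkene so that O1 can no longer reach C8a. The fallback closes the same bond by SNAr instead of palladium etherification. It sets out from 2: deoxyfluorination of the phenol (PhenoFluor, CsF, toluene, 110 °C) should give 1-(4-fluoro-3-iodo-5-methoxyphenyl)ethan-1-one F1. Suzuki–Miyaura coupling of F1 with 10 (Pd(PPh3)4, K3PO4, dioxane/H2O, 60 °C) should give 1-{4-fluoro-3-[(1Z,3R)-4-[(tert-butyldimethylsilyl)oxy]-3-hydroxy-3-methylbut-1-en-1-yl]-5-methoxyphenyl}ethan-1-one F2. Treatment with Cs2CO3 in DMSO at 90 °C should then displace the fluoride para to the acetyl group by the tertiary alkoxide, and the route is rejoined at 12.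

Step 5. Transesterification of the hindered tertiary alcohol may lie too far on the side of the open boronate, so that ring-closing metathesis is starved, or the cyclic hemiester may be lost by protodeboronation on isolation. The fallback replaces the tether by photochemical geometry control. It sets out from 6: Heck coupling with 3 at the C–I bond (Pd(OAc)2, Bu4NCl, NaHCO3, DMF, 60 °C) should give 4-acetyl-2-[(1E,3R)-4-[(tert-butyldimethylsilyl)oxy]-3-hydroxy-3-methylbut-1-en-1-yl]-6-methoxyphenyl trifluoromethanesulfonate F3. Triplet-sensitised E-to-Z isomerisation (fac-Ir(ppy)3, blue LEDs, MeCN, rt) should then give 11, now isolated. The route is rejoined at 11, which is closed to 12 under the second stage of step 6 (Pd(dppf)Cl2·CH2Cl2, Cs2CO3, dioxane, 100 °C).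

Step 4. Ylide attack at the CH2 group next to the quaternary carbon may be slow, and the elimination of dimethyl sulfide from the betaine may remain incomplete. The fallback installs the vinyl group by selenoxide elimination. It sets out from 5: opening with (phenylselanyl)methyllithium (from bis(phenylselanyl)methane and n-BuLi, THF, −78 °C) should give (2R)-1-[(tert-butyldimethylsilyl)oxy]-2-methyl-4-(phenylselanyl)butan-2-ol F4. Oxidation with H2O2 (THF, 0 °C to rt) and syn-elimination of the selenoxide should then give the allylic alcohol, and the route is rejoined at 6.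

Further compounds
F1 | step 6 | 1-(4-fluoro-3-iodo-5-methoxyphenyl)ethan-1-one | CC(=O)c1cc(I)c(F)c(OC)c1
F2 | step 6 | 1-{4-fluoro-3-[(1Z,3R)-4-[(tert-butyldimethylsilyl)oxy]-3-hydroxy-3-methylbut-1-en-1-yl]-5-methoxyphenyl}ethan-1-one | CC(C)(C)[Si](C)(C)OC[C@@](O)(C)/C=C\c1cc(C(C)=O)cc(OC)c1F
F3 | step 5 | 4-acetyl-2-[(1E,3R)-4-[(tert-butyldimethylsilyl)oxy]-3-hydroxy-3-methylbut-1-en-1-yl]-6-methoxyphenyl trifluoromethanesulfonate | CC(C)(C)[Si](C)(C)OC[C@@](O)(C)/C=C/c1cc(C(C)=O)cc(OC)c1OS(=O)(=O)C(F)(F)F
F4 | step 4 | (2R)-1-[(tert-butyldimethylsilyl)oxy]-2-methyl-4-(phenylselanyl)butan-2-ol | CC(C)(C)[Si](C)(C)OC[C@@](O)(C)CC[Se]c1ccccc1
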